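**Retrosynthetic overview**
1. Target 9 ⇒ bis-phenol 6 + 2 prenal: both 2H-pyran rings are closed last, in one operation (two-fold ortho-C-alkenylation, then oxa-6π electrocyclisation), on the unprotected, already stereodefined skeleton.
2. 6 ⇒ styrene 3 + (E)-alkenylboronate 5 by Ni–H enantioselective hydroalkenylation, which sets the (S) centre and keeps the E-alkene.
3. 5 ⇒ 3 + vinyl-Bpin (cross-metathesis); 3 ⇒ 4-hydroxy-2-methoxybenzaldehyde 1 (Wittig). One aldehyde supplies both aryl halves.
4. Ring order: the two benzene rings are bought; the two pyran rings form together in the final step.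

Assumption: the enantiomer of the chiral Ni ligand that delivers the (S) product is used (the sense of induction is checked on 6 by chiral HPLC and on 9 by optical rotation; the antipodal ligand is used if needed).

**Step 1**
Reactants: 1 4-hydroxy-2-methoxybenzaldehyde; 2 methyltriphenylphosphonium bromide
Product: 3 3-methoxy-4-vinylphenol (4-ethenyl-3-methoxyphenol)
Conditions: 2 (2.5 equiv), KOtBu (3.6 equiv), THF, 0 °C → rt; aq. NH4Cl work-up
Reagents that add atoms: methyltriphenylphosphonium bromide, C[P+](c1ccccc1)(c1ccccc1)c1ccccc1.[Br-]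
Why: Wittig methylenation; the first equivalent of base only makes the phenoxide, and excess unstabilised ylide still converts the deactivated aldehyde to the terminal alkene, as with vanillin-type aldehydes (no stereocentre formed).

**Step 2**
Reactants: 3 3-methoxy-4-vinylphenol; 4 vinylboronic acid pinacol ester
Product: 5 (E)-3-methoxy-4-[2-(4,4,5,5-tetramethyl-1,3,2-dioxaborolan-2-yl)ethenyl]phenol
Conditions: Hoveyda–Grubbs II (3 mol%), 4 (2 equiv), CH2Cl2, 40 °C
Reagents that add atoms: vinylboronic acid pinacol ester, C=CB1OC(C)(C)C(C)(C)O1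
Why: Olefin cross-metathesis of a styrene with vinyl-Bpin (a slow homodimeriser) is driven by ethene loss, gives the (E)-β-borylstyrene under thermodynamic control, and Ru carbenes tolerate the free phenol (no stereocentre formed).

**Step 3**
Reactants: 3 3-methoxy-4-vinylphenol (1.0 equiv); 5 (E)-alkenylboronate (1.5 equiv)
Product: 6 4,4'-[(1E,3S)-but-1-ene-1,3-diyl]bis(3-methoxyphenol)
Conditions: Ni(cod)2 (10 mol%), chiral spiro aminophosphine ligand L* (12 mol%), MeOH/THF, 40 °C
Reagents that add atoms: none
Why: Nickel hydride catalysed enantioselective hydroalkenylation of a styrene with an alkenylboron reagent (redox-neutral, MeOH as hydrogen source): Markovnikov Ni–H insertion into 3 gives an η3-benzyl nickel species, alkenyl transfer from 5 to the Ni–OMe centre and reductive elimination form the benzylic C–C bond with the E-alkene retained, and the chiral ligand fixes the face and hence the (S) centre, the phenols being only further protic groups in a methanolic medium.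

**Step 4 (key step)**
Reactants: 6 4,4'-[(1E,3S)-but-1-ene-1,3-diyl]bis(3-methoxyphenol); 7 3-methylbut-2-enal (prenal)
Product: 9 6,6'-[(1E,3S)-but-1-ene-1,3-diyl]bis(7-methoxy-2,2-dimethyl-2H-chromene), via bis(ortho-quinone methide) 8 (not isolated)
Conditions: Ti(OEt)4 (2.2 equiv), PhMe, reflux with removal of EtOH; then 7 (3 equiv), PhMe, reflux
Reagents that add atoms: 3-methylbut-2-enal, CC(C)=CC=O
Why: Two-fold titanium phenoxide ortho-C-alkylation with an enal (Casiraghi–Sartori 2H-chromene synthesis), dehydration to 8 and oxa-6π electrocyclisation close both pyran rings in the same flask; attack goes to the unhindered ortho carbon para to OMe on each ring, and the medium, free of Brønsted acid and strong base, leaves the (S) centre and the E-alkene untouched (no new stereocentre).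

**Compound list**
1 | 4-hydroxy-2-methoxybenzaldehyde | COc1cc(O)ccc1C=O | starting material
2 | methyltriphenylphosphonium bromide | C[P+](c1ccccc1)(c1ccccc1)c1ccccc1.[Br-] | starting material
3 | 3-methoxy-4-vinylphenol | COc1cc(O)ccc1C=C | intermediate
4 | vinylboronic acid pinacol ester (2-ethenyl-4,4,5,5-tetramethyl-1,3,2-dioxaborolane) | C=CB1OC(C)(C)C(C)(C)O1 | starting material
5 | (E)-3-methoxy-4-[2-(4,4,5,5-tetramethyl-1,3,2-dioxaborolan-2-yl)ethenyl]phenol | COc1cc(O)ccc1/C=C/B1OC(C)(C)C(C)(C)O1 | intermediate
6 | 4,4'-[(1E,3S)-but-1-ene-1,3-diyl]bis(3-methoxyphenol) | COc1cc(O)ccc1/C=C/[C@H](C)c1ccc(O)cc1OC | intermediate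
7 | 3-methylbut-2-enal (prenal) | CC(C)=CC=O | starting material
8 | bis(ortho-quinone methide): each aryl ring of 6 as a 6-(3-methylbut-2-enylidene)cyclohexa-2,4-dien-1-one (C=O at the former phenol carbon, dienylidene at the adjacent carbon para to OMe), (1E,3S)-butene linker unchanged | COC1=CC(=O)C(=CC=C(C)C)C=C1/C=C/[C@H](C)C1=CC(=CC=C(C)C)C(=O)C=C1OC | intermediate (not isolated)
9 | 6,6'-[(1E,3S)-but-1-ene-1,3-diyl]bis(7-methoxy-2,2-dimethyl-2H-chromene) | COc1cc2c(cc1/C=C/[C@H](C)c1cc3c(cc1OC)OC(C)(C)C=C3)C=CC(C)(C)O2 | target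

**Totals**
Total step count: 4. Longest linear sequence: 4 (1 → 3 → 5 → 6 → 9).

**Three steps most likely to fail, each with a fallback**

Step 3 (Ni–H hydroalkenylation). The risks are the free phenols, slow transmetalation of the pinacol ester, and the ortho-methoxy group eroding ee. The fallback sets out from 3 and comes back at 6. Compound 3 is silylated (TBSCl, imidazole, DMF) to tert-butyl(4-ethenyl-3-methoxyphenoxy)dimethylsilane F1. F1 undergoes Ni-catalysed asymmetric hydrovinylation with ethene ([(allyl)NiBr]2, chiral phosphoramidite, NaBArF, CH2Cl2, −70 °C) to give (S)-tert-butyl[4-(but-3-en-2-yl)-3-methoxyphenoxy]dimethylsilane F2, so the stereocentre is set on a single aryl unit. E-selective cross-metathesis of F2 with a second portion of F1 (Grubbs II, benzoquinone, CH2Cl2, 40 °C) then gives the (1E,3S)-bis(tert-butyldimethylsilyl) ether of 6 F3. TBAF (THF, 0 °C) releases 6.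

Step 4 (double annulation). The risks are annulation between OH and OMe on one ring, oligomeric titanium bis-phenoxides, and stalling after the first ring. The fallback sets out from 6 and comes back at 9. Both phenols are alkylated with 3-chloro-3-methylbut-1-yne (DBU, CuCl2 cat., MeCN, 0 °C) to give 4,4'-[(1E,3S)-but-1-ene-1,3-diyl]bis[2-methoxy-4-(2-methylbut-3-yn-2-yloxy)benzene] F4. Heating F4 (N,N-diethylaniline, 150–160 °C) triggers a two-fold aryl propargyl ether Claisen rearrangement, [1,5]-H shift and oxa-6π closure through the same dienone 8, again closing both pyran rings in one operation to give 9.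

Step 2 (cross-metathesis). The risks are chelation of the ortho-methoxystyrene to Ru, stilbene formation, and polymerisation of the vinylphenol. The fallback sets out from 1 and comes back at 5. Ohira–Bestmann homologation of 1 (dimethyl (1-diazo-2-oxopropyl)phosphonate, K2CO3, MeOH, rt) gives 4-ethynyl-3-methoxyphenol F5. Copper-catalysed syn, anti-Markovnikov borylation–protonation of F5 (B2pin2, CuCl/Xantphos, NaOtBu, MeOH, THF, rt) gives 5.

**Further compounds**
F1 | step 3 | tert-butyl(4-ethenyl-3-methoxyphenoxy)dimethylsilane | COc1cc(O[Si](C)(C)C(C)(C)C)ccc1C=C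
F2 | step 3 | (S)-tert-butyl[4-(but-3-en-2-yl)-3-methoxyphenoxy]dimethylsilane | C=C[C@H](C)c1ccc(O[Si](C)(C)C(C)(C)C)cc1OC
F3 | step 3 | (1E,3S)-bis(tert-butyldimethylsilyl) ether of 6 | COc1cc(O[Si](C)(C)C(C)(C)C)ccc1/C=C/[C@H](C)c1ccc(O[Si](C)(C)C(C)(C)C)cc1OC
F4 | step 4 | 4,4'-[(1E,3S)-but-1-ene-1,3-diyl]bis[2-methoxy-4-(2-methylbut-3-yn-2-yloxy)benzene] | COc1cc(OC(C)(C)C#C)ccc1/C=C/[C@H](C)c1ccc(OC(C)(C)C#C)cc1OC
F5 | step 2 | 4-ethynyl-3-methoxyphenol | COc1cc(O)ccc1C#C
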